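# Proposed synthesis of (R)-5,7-dihydroxy-6-(2-hydroxy-3-methylbut-3-enyl)-4'-methoxyisoflavone (27) by ring-A benzannulation

## The problem

Compound 27 is an isoflavone: a chromen-4-one (rings A and C) carrying a 4-methoxyphenyl ring B on C3, free hydroxyls on C5 and C7 and, between them on C6, an (R)-2-hydroxy-3-methylbut-3-enyl chain. Ring A is a phloroglucinol in which C6 and C8 are each flanked by two oxygens, so attaching the chain to a finished 5,7-dihydroxyisoflavone, or closing ring C on an undifferentiated triol, leads to 6/8 mixtures. Seen from the other side, ring C must close on the one oxygen that lies para to the chain (O1 on C8a); O5 and O7 both end as free hydroxyls and need not be told apart for the constitution. The only stereocentre, C2'', is a secondary allylic carbinol two bonds away from the ring: nothing in the molecule can control it and it controls nothing, so it has to be set by a reagent and then merely preserved. The isopropenyl carbinol next to two phenols is the fragile part: acid can close it onto a phenol (chromane formation) or ionise it, the 1,1-disubstituted alkene rules out hydrogenolysis, and the chromenone opens at C2 under strong aqueous base. The feature that makes the chosen route possible is the alternation around ring A (O on C5, carbon on C6, O on C7, H on C8, O on C8a, carbon on C4a). This is exactly the pattern obtained when a ketene carbon (C5), the two carbons of a siloxyalkyne (C6 with the chain, C7 with its oxygen) and C2–C4 of a 3-alkoxycyclobutenone (C8, C8a with its oxygen, C4a) are joined into a benzene ring.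

## Retrosynthesis

**27 ⇒ 26 ⇒ 25 (no skeletal bond cut).** The last operations only unmask three oxygens. The acetal on O5 and the silyl ether on the chain of 25 are removed first by acid, while O7 stays silylated in 26; the aryl silyl ether then falls to buffered fluoride. With this order the only phenol present during the acid step is the chelated 5-OH, which is a poor nucleophile towards the side-chain alkene. The reverse order would expose the free 7-OH to acid.

**25 ⇒ 23 (cut O1–C2 and C2–C3, ring C).** Ring C is taken apart to the 2-hydroxydeoxybenzoin 23 and a one-carbon formamide-acetal unit, the forward reaction passing through enaminone 24. The alternative cut at C3–C1' (cross-coupling of a 3-iodochromone) would need an electrophilic iodination that the side-chain alkene would not tolerate. Compound 23 already contains every carbon but one. The forward step asks that the only free phenol be the one on the future C8a, so that closure cannot occur on O5; this is why O5 is an acetal and O8a alone is liberated beforehand.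

**23 ⇒ 22 ⇒ 21 ⇒ 17 + 18 (cut C4–C4a).** The aryl–acyl bond is cut to aldehyde 18 and the aryl anion of 17, followed by oxidation of carbinol 21 to ketone 22 and oxidative removal of the benzyl-type ether to give 23. Friedel–Crafts or Hoesch acylation would need strong acid and offers no control over the two ring hydrogens. Directed metalation places the metal on the one C–H that lies between the acetal oxygen and the benzyl-type ether oxygen; the other C–H is shielded by the bulky silyl ether. There is a safety margin: acylation at the other ring hydrogen followed by closure on the same oxygen would still give 27 after deprotection, because O5 and O7 are interchangeable in the target. The forward reaction asks for addition without enolisation of 18.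

**17 ⇒ 16 ⇒ 8 + 11 (cut C5–C6 and C7–C8; C4a–C5 is broken and re-formed).** Phenol 16, the precursor of acetal 17, is disconnected across ring A into siloxyalkyne 8 and alkoxycyclobutenone 11. Against stepwise substitution of a phloroglucinol, this cut delivers the chain between a free hydroxyl and a silyl ether and tags the oxygen para to the chain as the only benzyl-type ether, all in one step. Both precursors are small, and only 8 is chiral. The forward reaction asks for one orientation in the ketene–alkyne cycloaddition and for survival of two silyl ethers and an enol ether at about 100 °C.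

**8 ⇒ 6 ⇒ 5 ⇒ 4 ⇒ 1 + 2.** The siloxyalkyne is traced to ester 6 by removing one carbon (ester-to-ynolate homologation through ynolate 7, then O-silylation). Ester 6 comes from hydroxy ester 5 by silylation, and 5 from aldol adduct 4 by methanolysis. The C2–C3 bond of 4 is cut to methacrolein 1 and the chiral acetate 2, whose dilithium enolate 3 sets the stereocentre. An acetate aldol was preferred to a propargylation because the facial sense of 2 is established for an aldehyde with the same substituent ranking and because the adduct can be purified by crystallisation.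

**11 ⇒ 9 + 10 (cut the enol ether C–O bond).** The cyclobutenone is obtained from the ethyl vinylogous ester 9 by alkoxy exchange with alcohol 10. The 4-methoxybenzyl group is chosen because it survives the thermolysis and the aryllithium, and can later be removed oxidatively without touching silyl ethers, acetal or alkene.

## Roads not taken

**Alternative 1: conjunctive coupling on a vinyl boronate.** The cut is at C6–C1'' and C2''–C3''. An ate complex from vinylboronic pinacol ester A3 and isopropenylmagnesium bromide A4 would be coupled with the 6-iodoisoflavone A2 under palladium catalysis with a chiral ferrocenyl bisphosphine; the aryl-palladium species triggers a 1,2-shift that gives boronate A1, and oxidation of the C–B bond with retention followed by acetal removal would finish the synthesis.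
- Merits: this road is clearly shorter than the chosen one, since A2 derives in a few steps from the commercial isoflavone A5, and it sets the stereocentre catalytically at a late stage.
- Weak points:
  - The 6/8 problem returns in the iodination of A5 derivatives.
  - A2 is a doubly ortho-substituted aryl iodide, and iodide is an inhibitor in this type of coupling.
  - The ate complex carries two alkenyl groups, either of which can act as acceptor or migrating group.
  - A1 is a secondary allylic boronate, prone to 1,3-boron shift, so the oxidation may give a transposed alcohol.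
  - Two acetals must finally be removed with acid in the presence of the free 7-OH and the allylic alcohol.
- Comparison: against the step-count advantage, the chosen plan sets regiochemistry that is fixed by construction and a stereocentre that comes from a well-understood aldol and travels as a robust silyl ether.

**Alternative 2: silanol-directed palladation and isoprene capture.** The cut is at C6–C1'' and C2''–O. The 5-O-silanol A7 would direct divalent palladium to C6–H, the aryl-palladium species would add to isoprene A8, and the resulting allyl-palladium would be captured by the silanol oxygen at the internal carbon under a chiral amino acid ligand and a silver oxidant, giving the bridged dioxasilepine A6.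
- Merits: the tether from O5 makes C6–H the only reachable ortho hydrogen, so the 6/8 question is solved by geometry; C–C bond, C–O bond and stereocentre are made in one step from a feedstock diene. If it worked it would be the shortest route of all.
- Weak points:
  - Silanol-directed C–H alkenylation of phenols is known, but enantioselective diene capture with seven-membered ring closure at the branched allyl terminus is not.
  - β-Hydride elimination to a diene, attack at the unsubstituted terminus and insertion at the more substituted alkene of A8 all compete.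
  - The chelated 5-OH is hard to silylate with a di-tert-butylsilyl unit.
  - C2–H of the chromenone is itself reactive towards divalent palladium.
- Comparison: the chosen plan is longer, but every bond-forming event has a close precedent, and the stereocentre does not depend on an untested enantio-determining step.

**Alternative 3: aryne annulation for ring C.** The cut is at O1–C8a and C4–C4a. Fluoride would release aryne A12 from silyl triflate A10; the enolate oxygen of hydroxyacrylate A11 adds at C8a (distal to the C5 alkoxy group), and the aryl anion at C4a attacks the ester with loss of methoxide to give isoflavone A9.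
- Merits: the step is convergent, brings in ring B and C3 in one piece, and its regiochemistry follows the reliable rule for 3-alkoxyarynes. As a way of making ring C it is at least as elegant as the enaminone closure used here.
- Weak points:
  - A10 is a hexasubstituted benzene in which chain, two acetals, silicon and triflate must stand in a defined order, so the whole ring-A problem (and more) is moved into its preparation.
  - The enolate can arylate at carbon instead of oxygen.
  - Fluoride threatens the silyl ether of the chain.
  - Two acetals must be removed by acid with the 7-OH free.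
- Comparison: the chosen plan answers the first weak point directly by assembling ring A with all substituents in a single step from two small fragments, and the last by keeping O7 silylated during the acid step.

Key step: step 6

Assumption: 3-ethoxycyclobut-2-en-1-one (9), the chiral acetate 2 and aldehyde 18 are taken as purchasable; 18 is distilled immediately before use because arylacetaldehydes oligomerise on storage.

Abbreviations used in names: TBS = tert-butyldimethylsilyl, TIPS = triisopropylsilyl, PMB = 4-methoxybenzyl, MOM = methoxymethyl.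

## Route

Step 1
Reactants: 1 methacrolein; 2 (R)-2-hydroxy-1,2,2-triphenylethyl acetate
Product: 4 (1R)-2-hydroxy-1,2,2-triphenylethyl (3R)-3-hydroxy-4-methylpent-4-enoate, via dilithium enolate 3 (not isolated)
Conditions: LiN(iPr)2 (2.2 equiv), THF, −78 → 0 °C; then 1, THF/2-methylbutane, −125 °C; aq. NH4Cl
Reagents that add atoms: none
Why: Acetate aldol addition of the doubly deprotonated chiral acetate; the (R)-reagent is known to attack the Re face of aldehydes (isobutyraldehyde gives the (R)-β-hydroxy acid), and methacrolein has the same ranking at the carbinol carbon (O > alkenyl > CH2C=O), so Re attack should set C3 as R, the future C2''. The adduct should be crystalline, so the minor diastereomer can be removed by recrystallisation.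

Step 2
Reactants: 4 (1R)-2-hydroxy-1,2,2-triphenylethyl (3R)-3-hydroxy-4-methylpent-4-enoate
Product: 5 methyl (3R)-3-hydroxy-4-methylpent-4-enoate
Conditions: K2CO3 (cat.), MeOH, 0 °C → rt
Reagents that add atoms: methanol, CO
Why: Base-catalysed transesterification releases the triphenylethanediol auxiliary; the carbinol stereocentre is not acidic and the mild carbonate should not induce retro-aldol cleavage or dehydration.

Step 3
Reactants: 5 methyl (3R)-3-hydroxy-4-methylpent-4-enoate
Product: 6 methyl (3R)-3-(TBS-oxy)-4-methylpent-4-enoate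
Conditions: TBSCl, imidazole, DMF, rt
Reagents that add atoms: tert-butyldimethylsilyl chloride, CC(C)(C)[Si](C)(C)Cl
Why: Standard silylation of a secondary alcohol; the TBS ether shields the carbinol against the strong bases, the thermolysis and the oxidants that follow.

Step 4
Reactants: 6 methyl (3R)-3-(TBS-oxy)-4-methylpent-4-enoate
Product: 8 (3R)-3-(TBS-oxy)-2-methyl-6-(TIPS-oxy)hex-1-en-5-yne, via lithium ynolate 7 (not isolated)
Conditions: CH2Br2, lithium 2,2,6,6-tetramethylpiperidide (from the amine and n-BuLi), THF, −78 °C; n-BuLi, −78 °C → rt; TIPSCl, 0 °C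
Reagents that add atoms: dibromomethane, BrCBr; triisopropylsilyl chloride, CC(C)[Si](Cl)(C(C)C)C(C)C
Why: Kowalski ester homologation: dibromomethyllithium adds to the ester, the dibromoketone enolate undergoes bromine–lithium exchange and the carbenoid rearranges by 1,2-alkyl shift to ynolate 7, which the bulky chlorosilane traps on oxygen. The stereocentre is β to the reacting carbon and takes no part.

Step 5
Reactants: 9 3-ethoxycyclobut-2-en-1-one; 10 4-methoxybenzyl alcohol
Product: 11 3-(PMB-oxy)cyclobut-2-en-1-one
Conditions: pyridinium p-toluenesulfonate (cat.), PhMe, 45 °C, reduced pressure (EtOH removed)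
Reagents that add atoms: none
Why: Acid-catalysed alkoxy exchange of a vinylogous ester (addition of 10 at C3 of the O-protonated enone, loss of ethanol); removal of ethanol drives the equilibrium, and the weak pyridinium acid should spare the strained ring and the benzylic alcohol.

Step 6
Reactants: 8 (3R)-3-(TBS-oxy)-2-methyl-6-(TIPS-oxy)hex-1-en-5-yne; 11 3-(PMB-oxy)cyclobut-2-en-1-one
Product: 16 2-[(2R)-2-(TBS-oxy)-3-methylbut-3-enyl]-5-(PMB-oxy)-3-(TIPS-oxy)phenol, via vinylketene 12 (not isolated), via vinylcyclobutenone 13 (not isolated), via dienylketene 14 (not isolated), via cyclohexadienone 15 (not isolated)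
Conditions: PhMe (degassed), 80 °C, then 110 °C
Reagents that add atoms: none
Why: Heating 11 causes conrotatory four-electron ring opening to vinylketene 12, whose electrophilic ketene carbon is attacked by the oxygen-polarised, nucleophilic C5 of siloxyalkyne 8 in a (2+2) cycloaddition that gives vinylcyclobutenone 13 with the chain next to the carbonyl. A second, reversible four-electron opening gives dienylketene 14, and ring A closes by thermally allowed disrotatory six-electron electrocyclisation between the ketene carbon and the enol-ether methylene, forming the six-membered carbocycle as cyclohexadienone 15, which tautomerises irreversibly to phenol 16. The closest known reaction type is the Danheiser benzannulation of cyclobutenones with siloxyalkynes, which gives resorcinol monosilyl ethers; here the alkoxy group of the cyclobutenone supplies the third oxygen. No stereocentre is created (the sp3 carbon of 13 is lost on aromatisation), and C2'', insulated by a methylene group, should pass through the neutral thermolysis unchanged. The one selectivity needed is the orientation of the (2+2) step, which the matched polarity of ketene carbon and siloxyalkyne β-carbon secures; it places the chain between the free hydroxyl and the silyl ether and the PMB ether para to it, so that the future O1 is the only benzyl-type ether.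

Step 7
Reactants: 16 2-[(2R)-2-(TBS-oxy)-3-methylbut-3-enyl]-5-(PMB-oxy)-3-(TIPS-oxy)phenol
Product: 17 1-[(2R)-2-(TBS-oxy)-3-methylbut-3-enyl]-2-(MOM-oxy)-4-(PMB-oxy)-6-(TIPS-oxy)benzene
Conditions: MOMCl, iPr2NEt, Bu4NI (cat.), CH2Cl2, 0 °C → rt
Reagents that add atoms: chloromethyl methyl ether, COCCl
Why: O-Alkylation of the only free phenol under amine base, mild enough to avoid silyl migration; the MOM group masks O5 for the ring closure and serves as the directing group for the next step.

Step 8
Reactants: 17 1-[(2R)-2-(TBS-oxy)-3-methylbut-3-enyl]-2-(MOM-oxy)-4-(PMB-oxy)-6-(TIPS-oxy)benzene; 18 4-methoxyphenylacetaldehyde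
Product: 21 1-{3-[(2R)-2-(TBS-oxy)-3-methylbut-3-enyl]-2-(MOM-oxy)-6-(PMB-oxy)-4-(TIPS-oxy)phenyl}-2-(4-methoxyphenyl)ethan-1-ol (epimer mixture at the carbinol carbon), via aryllithium 19 (not isolated), via arylcerium dichloride 20 (not isolated)
Conditions: n-BuLi, THF, 0 °C; CeCl3 (anhydrous), −78 °C; 18, −78 °C; aq. NH4Cl
Reagents that add atoms: none
Why: Directed ortho-metalation removes the ring hydrogen flanked by the MOM and PMB oxygens (the other ring hydrogen is shielded by the TIPS ether), and transmetalation to the less basic organocerium lets the hindered aryl nucleophile add to the enolisable aldehyde. The new carbinol centre is not controlled and is destroyed in step 9.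

Step 9
Reactants: 21 1-{3-[(2R)-2-(TBS-oxy)-3-methylbut-3-enyl]-2-(MOM-oxy)-6-(PMB-oxy)-4-(TIPS-oxy)phenyl}-2-(4-methoxyphenyl)ethan-1-ol
Product: 22 1-{3-[(2R)-2-(TBS-oxy)-3-methylbut-3-enyl]-2-(MOM-oxy)-6-(PMB-oxy)-4-(TIPS-oxy)phenyl}-2-(4-methoxyphenyl)ethan-1-one
Conditions: Dess–Martin periodinane, NaHCO3, CH2Cl2, 0 °C → rt
Reagents that add atoms: none
Why: Buffered hypervalent-iodine oxidation of a secondary benzylic alcohol to the deoxybenzoin; neutral conditions avoid ionisation of the electron-rich benzylic carbinol and leave silyl ethers, acetal and alkene untouched.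

Step 10
Reactants: 22 1-{3-[(2R)-2-(TBS-oxy)-3-methylbut-3-enyl]-2-(MOM-oxy)-6-(PMB-oxy)-4-(TIPS-oxy)phenyl}-2-(4-methoxyphenyl)ethan-1-one
Product: 23 1-{3-[(2R)-2-(TBS-oxy)-3-methylbut-3-enyl]-6-hydroxy-2-(MOM-oxy)-4-(TIPS-oxy)phenyl}-2-(4-methoxyphenyl)ethan-1-one
Conditions: DDQ, CH2Cl2/pH 7 buffer, 0 °C → rt
Reagents that add atoms: none
Why: Oxidative PMB cleavage (hydride abstraction at the ether-activated benzylic carbon, hydrolysis of the oxocarbenium ion) frees only the oxygen para to the chain. The ketone methylene lacks an oxygen donor and ring A is deactivated by the acyl group, so both should be spared.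

Step 11
Reactants: 23 1-{3-[(2R)-2-(TBS-oxy)-3-methylbut-3-enyl]-6-hydroxy-2-(MOM-oxy)-4-(TIPS-oxy)phenyl}-2-(4-methoxyphenyl)ethan-1-one
Product: 25 6-[(2R)-2-(TBS-oxy)-3-methylbut-3-enyl]-5-(MOM-oxy)-3-(4-methoxyphenyl)-7-(TIPS-oxy)-4H-chromen-4-one, via enaminone 24 (not isolated)
Conditions: Me2NCH(OMe)2, PhMe, 80 °C
Reagents that add atoms: N,N-dimethylformamide dimethyl acetal, COC(OC)N(C)C
Why: Standard isoflavone closure of a 2-hydroxydeoxybenzoin: condensation at the active methylene gives enaminone 24, and the only free phenol adds to its β-carbon with loss of dimethylamine. Because O5 is an acetal, ring C can form only on the oxygen para to the chain, which fixes the 6-substitution.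

Step 12
Reactants: 25 6-[(2R)-2-(TBS-oxy)-3-methylbut-3-enyl]-5-(MOM-oxy)-3-(4-methoxyphenyl)-7-(TIPS-oxy)-4H-chromen-4-one
Product: 26 5-hydroxy-6-[(2R)-2-hydroxy-3-methylbut-3-enyl]-3-(4-methoxyphenyl)-7-(TIPS-oxy)-4H-chromen-4-one
Conditions: HCl (0.5 M in MeOH), THF, 0 °C → rt
Reagents that add atoms: none
Why: Acid methanolysis cleaves the peri MOM acetal (the liberated 5-OH is held by hydrogen bonding to the C4 carbonyl) and the secondary alkyl TBS ether, while the aryl TIPS ether should resist dilute acid. With O7 still silylated and O5 chelated, no nucleophilic phenol is available to add to the side-chain alkene.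

Step 13
Reactants: 26 5-hydroxy-6-[(2R)-2-hydroxy-3-methylbut-3-enyl]-3-(4-methoxyphenyl)-7-(TIPS-oxy)-4H-chromen-4-one
Product: 27 5,7-dihydroxy-6-[(2R)-2-hydroxy-3-methylbut-3-enyl]-3-(4-methoxyphenyl)-4H-chromen-4-one
Conditions: Bu4NF, AcOH, THF, 0 °C
Reagents that add atoms: none
Why: Fluoride cleavage of an aryl silyl ether, fast at low temperature; acetic acid buffers the phenoxide so that the chromenone is not opened at C2, and no acid strong enough to affect the allylic alcohol is present.

## Compound list

1 | methacrolein (2-methylprop-2-enal) | C=C(C)C=O | starting material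
2 | (R)-2-hydroxy-1,2,2-triphenylethyl acetate | CC(=O)O[C@H](c1ccccc1)C(O)(c1ccccc1)c1ccccc1 | starting material
3 | dilithium enolate of 2 (lithium alkoxide and lithium ester enolate) | [Li]OC(=C)O[C@H](c1ccccc1)C(O[Li])(c1ccccc1)c1ccccc1 | intermediate
4 | (1R)-2-hydroxy-1,2,2-triphenylethyl (3R)-3-hydroxy-4-methylpent-4-enoate | C=C(C)[C@H](O)CC(=O)O[C@H](c1ccccc1)C(O)(c1ccccc1)c1ccccc1 | intermediate
5 | methyl (3R)-3-hydroxy-4-methylpent-4-enoate | C=C(C)[C@H](O)CC(=O)OC | intermediate
6 | methyl (3R)-3-(tert-butyldimethylsilyloxy)-4-methylpent-4-enoate | C=C(C)[C@H](O[Si](C)(C)C(C)(C)C)CC(=O)OC | intermediate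
7 | lithium (4R)-4-(tert-butyldimethylsilyloxy)-5-methylhex-5-en-1-yn-1-olate | C=C(C)[C@H](O[Si](C)(C)C(C)(C)C)CC#CO[Li] | intermediate
8 | (3R)-3-(tert-butyldimethylsilyloxy)-2-methyl-6-(triisopropylsilyloxy)hex-1-en-5-yne | C=C(C)[C@H](O[Si](C)(C)C(C)(C)C)CC#CO[Si](C(C)C)(C(C)C)C(C)C | intermediate
9 | 3-ethoxycyclobut-2-en-1-one | CCOC1=CC(=O)C1 | starting material
10 | 4-methoxybenzyl alcohol | COc1ccc(CO)cc1 | starting material
11 | 3-[(4-methoxybenzyl)oxy]cyclobut-2-en-1-one | O=C1C=C(OCc2ccc(OC)cc2)C1 | intermediate
12 | 3-[(4-methoxybenzyl)oxy]buta-1,3-dien-1-one (vinylketene) | O=C=CC(=C)OCc1ccc(OC)cc1 | intermediate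
13 | 2-[(2R)-2-(tert-butyldimethylsilyloxy)-3-methylbut-3-enyl]-4-{1-[(4-methoxybenzyl)oxy]ethenyl}-3-(triisopropylsilyloxy)cyclobut-2-en-1-one (both C4 epimers) | C=C(C)[C@H](O[Si](C)(C)C(C)(C)C)CC1=C(O[Si](C(C)C)(C(C)C)C(C)C)C(C(=C)OCc2ccc(OC)cc2)C1=O | intermediate
14 | (3E)-2-[(2R)-2-(tert-butyldimethylsilyloxy)-3-methylbut-3-enyl]-5-[(4-methoxybenzyl)oxy]-3-(triisopropylsilyloxy)hexa-1,3,5-trien-1-one (dienylketene) | C=C(C)[C@H](O[Si](C)(C)C(C)(C)C)CC(=C=O)/C(O[Si](C(C)C)(C(C)C)C(C)C)=C\C(=C)OCc1ccc(OC)cc1 | intermediate
15 | 2-[(2R)-2-(tert-butyldimethylsilyloxy)-3-methylbut-3-enyl]-5-[(4-methoxybenzyl)oxy]-3-(triisopropylsilyloxy)cyclohexa-2,4-dien-1-one | C=C(C)[C@H](O[Si](C)(C)C(C)(C)C)CC1=C(O[Si](C(C)C)(C(C)C)C(C)C)C=C(OCc2ccc(OC)cc2)CC1=O | intermediate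
16 | 2-[(2R)-2-(tert-butyldimethylsilyloxy)-3-methylbut-3-enyl]-5-[(4-methoxybenzyl)oxy]-3-(triisopropylsilyloxy)phenol | C=C(C)[C@H](O[Si](C)(C)C(C)(C)C)Cc1c(O)cc(OCc2ccc(OC)cc2)cc1O[Si](C(C)C)(C(C)C)C(C)C | intermediate
17 | 1-[(2R)-2-(tert-butyldimethylsilyloxy)-3-methylbut-3-enyl]-2-(methoxymethoxy)-4-[(4-methoxybenzyl)oxy]-6-(triisopropylsilyloxy)benzene | C=C(C)[C@H](O[Si](C)(C)C(C)(C)C)Cc1c(OCOC)cc(OCc2ccc(OC)cc2)cc1O[Si](C(C)C)(C(C)C)C(C)C | intermediate
18 | 4-methoxyphenylacetaldehyde | COc1ccc(CC=O)cc1 | starting material
19 | {3-[(2R)-2-(tert-butyldimethylsilyloxy)-3-methylbut-3-enyl]-2-(methoxymethoxy)-6-[(4-methoxybenzyl)oxy]-4-(triisopropylsilyloxy)phenyl}lithium | C=C(C)[C@H](O[Si](C)(C)C(C)(C)C)Cc1c(OCOC)c([Li])c(OCc2ccc(OC)cc2)cc1O[Si](C(C)C)(C(C)C)C(C)C | intermediate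
20 | dichloro{3-[(2R)-2-(tert-butyldimethylsilyloxy)-3-methylbut-3-enyl]-2-(methoxymethoxy)-6-[(4-methoxybenzyl)oxy]-4-(triisopropylsilyloxy)phenyl}cerium | C=C(C)[C@H](O[Si](C)(C)C(C)(C)C)Cc1c(OCOC)c([Ce](Cl)Cl)c(OCc2ccc(OC)cc2)cc1O[Si](C(C)C)(C(C)C)C(C)C | intermediate
21 | 1-{3-[(2R)-2-(tert-butyldimethylsilyloxy)-3-methylbut-3-enyl]-2-(methoxymethoxy)-6-[(4-methoxybenzyl)oxy]-4-(triisopropylsilyloxy)phenyl}-2-(4-methoxyphenyl)ethan-1-ol (both carbinol epimers) | C=C(C)[C@H](O[Si](C)(C)C(C)(C)C)Cc1c(OCOC)c(C(O)Cc2ccc(OC)cc2)c(OCc2ccc(OC)cc2)cc1O[Si](C(C)C)(C(C)C)C(C)C | intermediate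
22 | 1-{3-[(2R)-2-(tert-butyldimethylsilyloxy)-3-methylbut-3-enyl]-2-(methoxymethoxy)-6-[(4-methoxybenzyl)oxy]-4-(triisopropylsilyloxy)phenyl}-2-(4-methoxyphenyl)ethan-1-one | C=C(C)[C@H](O[Si](C)(C)C(C)(C)C)Cc1c(OCOC)c(C(=O)Cc2ccc(OC)cc2)c(OCc2ccc(OC)cc2)cc1O[Si](C(C)C)(C(C)C)C(C)C | intermediate
23 | 1-{3-[(2R)-2-(tert-butyldimethylsilyloxy)-3-methylbut-3-enyl]-6-hydroxy-2-(methoxymethoxy)-4-(triisopropylsilyloxy)phenyl}-2-(4-methoxyphenyl)ethan-1-one | C=C(C)[C@H](O[Si](C)(C)C(C)(C)C)Cc1c(OCOC)c(C(=O)Cc2ccc(OC)cc2)c(O)cc1O[Si](C(C)C)(C(C)C)C(C)C | intermediate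
24 | 1-{3-[(2R)-2-(tert-butyldimethylsilyloxy)-3-methylbut-3-enyl]-6-hydroxy-2-(methoxymethoxy)-4-(triisopropylsilyloxy)phenyl}-3-(dimethylamino)-2-(4-methoxyphenyl)prop-2-en-1-one | C=C(C)[C@H](O[Si](C)(C)C(C)(C)C)Cc1c(OCOC)c(C(=O)C(=CN(C)C)c2ccc(OC)cc2)c(O)cc1O[Si](C(C)C)(C(C)C)C(C)C | intermediate
25 | 6-[(2R)-2-(tert-butyldimethylsilyloxy)-3-methylbut-3-enyl]-5-(methoxymethoxy)-3-(4-methoxyphenyl)-7-(triisopropylsilyloxy)-4H-chromen-4-one | C=C(C)[C@H](O[Si](C)(C)C(C)(C)C)Cc1c(O[Si](C(C)C)(C(C)C)C(C)C)cc2occ(-c3ccc(OC)cc3)c(=O)c2c1OCOC | intermediate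
26 | 5-hydroxy-6-[(2R)-2-hydroxy-3-methylbut-3-enyl]-3-(4-methoxyphenyl)-7-(triisopropylsilyloxy)-4H-chromen-4-one | C=C(C)[C@H](O)Cc1c(O[Si](C(C)C)(C(C)C)C(C)C)cc2occ(-c3ccc(OC)cc3)c(=O)c2c1O | intermediate
27 | 5,7-dihydroxy-6-[(2R)-2-hydroxy-3-methylbut-3-enyl]-3-(4-methoxyphenyl)-4H-chromen-4-one | C=C(C)[C@H](O)Cc1c(O)cc2occ(-c3ccc(OC)cc3)c(=O)c2c1O | target

## Step count and least certain steps

Total: 13 steps. Longest linear sequence: 12 steps (steps 1–4 and 6–13); step 5 is a one-step side branch.

**Step 6 (key step).** The donor-substituted cyclobutenone may open too slowly at temperatures the siloxyalkyne tolerates. The vinylketene, once formed, may be consumed by dimerisation or by acylating the product phenol. The siloxyalkyne may isomerise by thermal 1,3-silyl shift to a silylketene. Fallback: form vinylketene 12 by dehydrochlorination instead of electrocyclic opening. Setting out from 10, trialkylphosphine-catalysed conjugate addition to methyl but-2-ynoate should give methyl (2E)-3-[(4-methoxybenzyl)oxy]but-2-enoate F1. Saponification with LiOH gives (2E)-3-[(4-methoxybenzyl)oxy]but-2-enoic acid F2, and 1-chloro-N,N,2-trimethylprop-1-en-1-amine converts it under neutral conditions into (2E)-3-[(4-methoxybenzyl)oxy]but-2-enoyl chloride F3. Slow addition of Et3N to F3 and 8 in PhMe removes a γ-proton and releases 12 in the presence of the alkyne; warming then completes the sequence through 13, 14 and 15, and the route is rejoined at 16.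

**Step 5.** The strained vinylogous ester may be opened by the alcohol at the carbonyl carbon rather than exchanged at C3, or 10 may self-etherify under acid, and the equilibrium may stay incomplete. Fallback: from 9, hydrolysis with dilute aqueous HCl to cyclobutane-1,3-dione F4, then Mitsunobu O-alkylation of this vinylogous acid with 10 (PPh3, diisopropyl azodicarboxylate, THF, 0 °C), returning to 11.

**Step 4.** The amide base may deprotonate the ester α-position before the carbenoid adds, and the enolate can expel the β-silanolate; the ynolate may also be silylated on carbon. Fallback: from 6, reduction with i-Bu2AlH at −78 °C to (3R)-3-(tert-butyldimethylsilyloxy)-4-methylpent-4-enal F5, then homologation with the Ohira–Bestmann reagent (K2CO3, MeOH) to tert-butyldimethyl{[(3R)-2-methylhex-1-en-5-yn-3-yl]oxy}silane F6. Deprotonation of F6 with n-BuLi and oxidation of the acetylide with LiOOt-Bu gives ynolate 7, which is trapped with TIPS triflate to return to 8.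

**Step 8.** Proton transfer may compete with addition: enolisation of 18 by the hindered aryl metal, deprotonation at the PMB benzylic position (followed by Wittig rearrangement), or at C1'' (followed by loss of silanolate). Fallback: reverse the polarity of the C–C bond formation. From 17, the same lithiation is quenched with DMF, a non-enolisable electrophile, to give 3-[(2R)-2-(tert-butyldimethylsilyloxy)-3-methylbut-3-enyl]-2-(methoxymethoxy)-6-[(4-methoxybenzyl)oxy]-4-(triisopropylsilyloxy)benzaldehyde F7; addition of 4-methoxybenzylmagnesium chloride at −78 °C then returns to 21.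

**Step 12.** Under protic acid the freed allylic alcohol may ionise (transposition or loss of configuration), the isopropenyl group may be protonated and captured by a phenol, or TBS cleavage may stall. Fallback: remove the acetal without protic acid while every hydroxyl stays masked. From 25, Me3SiOTf with 2,2'-bipyridyl in CH2Cl2 at 0 °C followed by water exchanges the aryl MOM ether for a labile silyl ether and then the phenol, giving 6-[(2R)-2-(tert-butyldimethylsilyloxy)-3-methylbut-3-enyl]-5-hydroxy-3-(4-methoxyphenyl)-7-(triisopropylsilyloxy)-4H-chromen-4-one F8; a single treatment with Bu4NF/AcOH then removes both silyl groups and returns to 27.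

## Further compounds

F1 | step 6 | methyl (2E)-3-[(4-methoxybenzyl)oxy]but-2-enoate | COC(=O)/C=C(\C)OCc1ccc(OC)cc1
F2 | step 6 | (2E)-3-[(4-methoxybenzyl)oxy]but-2-enoic acid | OC(=O)/C=C(\C)OCc1ccc(OC)cc1
F3 | step 6 | (2E)-3-[(4-methoxybenzyl)oxy]but-2-enoyl chloride | ClC(=O)/C=C(\C)OCc1ccc(OC)cc1
F4 | step 5 | cyclobutane-1,3-dione | O=C1CC(=O)C1
F5 | step 4 | (3R)-3-(tert-butyldimethylsilyloxy)-4-methylpent-4-enal | C=C(C)[C@H](O[Si](C)(C)C(C)(C)C)CC=O
F6 | step 4 | tert-butyldimethyl{[(3R)-2-methylhex-1-en-5-yn-3-yl]oxy}silane | C=C(C)[C@H](O[Si](C)(C)C(C)(C)C)CC#C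
F7 | step 8 | 3-[(2R)-2-(tert-butyldimethylsilyloxy)-3-methylbut-3-enyl]-2-(methoxymethoxy)-6-[(4-methoxybenzyl)oxy]-4-(triisopropylsilyloxy)benzaldehyde | C=C(C)[C@H](O[Si](C)(C)C(C)(C)C)Cc1c(OCOC)c(C=O)c(OCc2ccc(OC)cc2)cc1O[Si](C(C)C)(C(C)C)C(C)C
F8 | step 12 | 6-[(2R)-2-(tert-butyldimethylsilyloxy)-3-methylbut-3-enyl]-5-hydroxy-3-(4-methoxyphenyl)-7-(triisopropylsilyloxy)-4H-chromen-4-one | C=C(C)[C@H](O[Si](C)(C)C(C)(C)C)Cc1c(O[Si](C(C)C)(C(C)C)C(C)C)cc2occ(-c3ccc(OC)cc3)c(=O)c2c1O
A1 | alternative 1 | 5,7-bis(methoxymethoxy)-3-(4-methoxyphenyl)-6-[(2R)-3-methyl-2-(4,4,5,5-tetramethyl-1,3,2-dioxaborolan-2-yl)but-3-enyl]-4H-chromen-4-one | C=C(C)[C@H](B1OC(C)(C)C(C)(C)O1)Cc1c(OCOC)cc2occ(-c3ccc(OC)cc3)c(=O)c2c1OCOC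
A2 | alternative 1 | 6-iodo-5,7-bis(methoxymethoxy)-3-(4-methoxyphenyl)-4H-chromen-4-one | Ic1c(OCOC)cc2occ(-c3ccc(OC)cc3)c(=O)c2c1OCOC
A3 | alternative 1 | vinylboronic acid pinacol ester | C=CB1OC(C)(C)C(C)(C)O1
A4 | alternative 1 | isopropenylmagnesium bromide | C=C(C)[Mg]Br
A5 | alternative 1 | 5,7-dihydroxy-3-(4-methoxyphenyl)-4H-chromen-4-one | COc1ccc(-c2coc3cc(O)cc(O)c3c2=O)cc1
A6 | alternative 2 | di-tert-butylsilylene-bridged 7-O-methoxymethyl derivative of the target (seven-membered dioxasilepine from O5 to the C2'' oxygen, R at C2'') | C=C(C)[C@H]1Cc2c(OCOC)cc3occ(-c4ccc(OC)cc4)c(=O)c3c2O[Si](C(C)(C)C)(C(C)(C)C)O1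
A7 | alternative 2 | 5-[di-tert-butyl(hydroxy)silyloxy]-7-(methoxymethoxy)-3-(4-methoxyphenyl)-4H-chromen-4-one | COCOc1cc(O[Si](O)(C(C)(C)C)C(C)(C)C)c2c(=O)c(-c3ccc(OC)cc3)coc2c1
A8 | alternative 2 | isoprene | C=CC(C)=C
A9 | alternative 3 | 6-[(2R)-2-(tert-butyldimethylsilyloxy)-3-methylbut-3-enyl]-5,7-bis(methoxymethoxy)-3-(4-methoxyphenyl)-4H-chromen-4-one | C=C(C)[C@H](O[Si](C)(C)C(C)(C)C)Cc1c(OCOC)cc2occ(-c3ccc(OC)cc3)c(=O)c2c1OCOC
A10 | alternative 3 | 4-[(2R)-2-(tert-butyldimethylsilyloxy)-3-methylbut-3-enyl]-3,5-bis(methoxymethoxy)-2-(trimethylsilyl)phenyl trifluoromethanesulfonate | C=C(C)[C@H](O[Si](C)(C)C(C)(C)C)Cc1c(OCOC)cc(OS(=O)(=O)C(F)(F)F)c([Si](C)(C)C)c1OCOC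
A11 | alternative 3 | methyl 3-hydroxy-2-(4-methoxyphenyl)prop-2-enoate | COC(=O)C(=CO)c1ccc(OC)cc1
A12 | alternative 3 | 4-[(2R)-2-(tert-butyldimethylsilyloxy)-3-methylbut-3-enyl]-3,5-bis(methoxymethoxy)-1,2-didehydrobenzene | C=C(C)[C@H](O[Si](C)(C)C(C)(C)C)CC1=C(OCOC)C#CC=C1OCOC
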